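Assumption: the target is taken exactly as the SMILES reads, (2S,6E,10E)-12-(3-formyl-2,4,5-trihydroxyphenyl)-2,6,10-trimethyldodeca-6,10-dienoic acid; benzene-1,2,4-triol and (2E,6E)-farnesyl bromide are taken as commercial.

## Retrosynthetic overview

1. Target 14 ⇐ acid-mediated removal of three MOM ethers from acid 13.
2. 13 ⇐ carbene-catalysed asymmetric redox hydration of α-methyl enal 12; this sets the only stereocentre (C2 of the acid) by enantioselective α-protonation.
3. 12 ⇐ allylic oxidation of the terminal E-methyl group of the farnesyl side chain in aryl aldehyde 10.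
4. 10 ⇐ ortho-lithiation/formylation of 7 between two OMOM groups; 7 ⇐ aryl–allyl coupling of aryl bromide 3 with (2E,6E)-farnesyl bromide 4; 3 ⇐ benzene-1,2,4-triol 1.
5. No ring is formed: the benzene ring comes intact from 1 and both E-olefins come from 4.

## Route

Step 1
Reactants: 1 benzene-1,2,4-triol
Product: 2 1,2,4-tris(methoxymethoxy)benzene
Conditions: MOMCl (4 equiv), i-Pr2NEt (5 equiv), CH2Cl2, 0 °C to rt, argon
Reagents that add atoms: chloromethyl methyl ether, COCCl
Why: Threefold O-alkylation (MOM protection) masks the air-sensitive triol and supplies the ortho-directing groups used in step 4.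

Step 2
Reactants: 2 1,2,4-tris(methoxymethoxy)benzene
Product: 3 1-bromo-2,4,5-tris(methoxymethoxy)benzene
Conditions: NBS (1.0 equiv), MeCN, 0 °C, dark
Reagents that add atoms: N-bromosuccinimide, O=C1CCC(=O)N1Br
Why: Electrophilic aromatic bromination goes to the position ortho to one OMOM and para to another, the site at which 1,2,4-trialkoxybenzenes are substituted selectively.

Step 3
Reactants: 3 1-bromo-2,4,5-tris(methoxymethoxy)benzene; 4 (2E,6E)-farnesyl bromide
Product: 7 1,2,4-tris(methoxymethoxy)-5-[(2E,6E)-3,7,11-trimethyldodeca-2,6,10-trien-1-yl]benzene, via aryllithium 5 (not isolated), via arylcopper 6 (not isolated)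
Conditions: n-BuLi (1.05 equiv), THF, −78 °C; CuBr·SMe2 (1.1 equiv), −78 to −40 °C; then 4, −78 to 0 °C
Reagents that add atoms: none
Why: Bromine–lithium exchange, transmetalation to a monovalent arylcopper and SN2 allylation of the primary allylic bromide form the aryl–CH2 bond without allylic transposition and keep the 2E,6E geometry.

Step 4
Reactants: 7 1,2,4-tris(methoxymethoxy)-5-[(2E,6E)-3,7,11-trimethyldodeca-2,6,10-trien-1-yl]benzene
Product: 10 2,3,6-tris(methoxymethoxy)-5-[(2E,6E)-3,7,11-trimethyldodeca-2,6,10-trien-1-yl]benzaldehyde, via aryllithium 8 (not isolated), via lithium hemiaminal alkoxide 9 (not isolated)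
Conditions: n-BuLi (1.2 equiv), TMEDA, THF, −40 to −10 °C; DMF (3 equiv), −78 °C to rt; H2O
Reagents that add atoms: N,N-dimethylformamide, CN(C)C=O
Why: Directed ortho-metalation removes the ring hydrogen flanked by two OMOM groups (cooperative direction, faster than the singly directed ring C–H or the benzylic CH2 at low temperature) and DMF formylates it; 9 is racemic and transient and collapses to the achiral aldehyde on quench.

Step 5
Reactants: 10 2,3,6-tris(methoxymethoxy)-5-[(2E,6E)-3,7,11-trimethyldodeca-2,6,10-trien-1-yl]benzaldehyde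
Product: 12 (2E,6E,10E)-12-[3-formyl-2,4,5-tris(methoxymethoxy)phenyl]-2,6,10-trimethyldodeca-2,6,10-trienal, via allylic alcohol 11 (not isolated)
Conditions: SeO2 (0.5 equiv), t-BuOOH (3 equiv), salicylic acid (10 mol %), CH2Cl2, 0 °C to rt, stopped near 60% conversion; filter; then MnO2 (15 equiv), CH2Cl2, rt
Reagents that add atoms: selenium dioxide, O=[Se]=O (delivers the oxygen atom); tert-butyl hydroperoxide, CC(C)(C)OO (terminal oxidant that reloads selenium)
Why: Riley allylic oxidation (ene reaction then [2,3]-shift) prefers the E-methyl of the least hindered, terminal trisubstituted olefin, and MnO2 converges the alcohol/aldehyde mixture to the E-enal without touching the aryl aldehyde.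

Step 6
Reactants: 12 (2E,6E,10E)-12-[3-formyl-2,4,5-tris(methoxymethoxy)phenyl]-2,6,10-trimethyldodeca-2,6,10-trienal
Product: 13 (2S,6E,10E)-12-[3-formyl-2,4,5-tris(methoxymethoxy)phenyl]-2,6,10-trimethyldodeca-6,10-dienoic acid
Conditions: cis-2-mesityl-5a,10b-dihydro-4H,6H-indeno[2,1-b][1,2,4]triazolo[4,3-d][1,4]oxazin-2-ium chloride (15 mol %, enantiomer giving the 2S acid), K2CO3 (1.0 equiv, 1 M aq.), brine, toluene, n-Bu4NBr (10 mol %), 4 °C, degassed, argon; then aq. HCl to pH 3
Reagents that add atoms: water, O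
Why: Proposed new method: carbene-catalysed internal redox hydration of an α-methyl-β-alkyl enal with enantioselective α-protonation — the carbene adds to the enal carbonyl (the aryl aldehyde is blocked by two ortho OMOM groups), the Breslow intermediate is protonated at Cβ, allylic 1,3-strain between the α-methyl and the N-mesityl ring fixes one azolium-enol geometry, the aminoindanol backbone shields one enol face so that bicarbonate/water protonates Cα from the other (2S is the aim; the sense cannot be predicted, so it is checked first on (E)-2-methylpent-2-enal), and water hydrolyses the acyl azolium before it re-enolises; the closest known reaction type is the carbene-catalysed redox hydration/esterification of enals with enantioselective protonation of α-halo- or α-fluoro-substituted azolium enolates, not yet shown for a purely alkyl-substituted enolate.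

Step 7
Reactants: 13 (2S,6E,10E)-12-[3-formyl-2,4,5-tris(methoxymethoxy)phenyl]-2,6,10-trimethyldodeca-6,10-dienoic acid
Product: 14 (2S,6E,10E)-12-(3-formyl-2,4,5-trihydroxyphenyl)-2,6,10-trimethyldodeca-6,10-dienoic acid (CNP0180353.1)
Conditions: 2 M aq. HCl/i-PrOH/THF (1:4:4), 40 °C, degassed, argon
Reagents that add atoms: none
Why: Acid-catalysed acetal hydrolysis removes the three MOM groups under conditions that do not epimerise the α-methyl acid; i-PrOH traps formaldehyde without esterifying the branched acid, and oxygen is excluded because the free hydroxyquinol is air-sensitive.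

## Compound list

1 | benzene-1,2,4-triol | Oc1ccc(O)c(O)c1 | starting material
2 | 1,2,4-tris(methoxymethoxy)benzene | COCOc1ccc(OCOC)c(OCOC)c1 | intermediate
3 | 1-bromo-2,4,5-tris(methoxymethoxy)benzene | Brc1cc(OCOC)c(OCOC)cc1OCOC | intermediate
4 | (2E,6E)-farnesyl bromide, (2E,6E)-1-bromo-3,7,11-trimethyldodeca-2,6,10-triene | CC(C)=CCC/C(C)=C/CC/C(C)=C/CBr | starting material
5 | [2,4,5-tris(methoxymethoxy)phenyl]lithium | [Li]c1cc(OCOC)c(OCOC)cc1OCOC | intermediate (not isolated)
6 | [2,4,5-tris(methoxymethoxy)phenyl]copper (monovalent copper) | [Cu]c1cc(OCOC)c(OCOC)cc1OCOC | intermediate (not isolated)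
7 | 1,2,4-tris(methoxymethoxy)-5-[(2E,6E)-3,7,11-trimethyldodeca-2,6,10-trien-1-yl]benzene | CC(C)=CCC/C(C)=C/CC/C(C)=C/Cc1cc(OCOC)c(OCOC)cc1OCOC | intermediate
8 | {2,3,6-tris(methoxymethoxy)-5-[(2E,6E)-3,7,11-trimethyldodeca-2,6,10-trien-1-yl]phenyl}lithium | CC(C)=CCC/C(C)=C/CC/C(C)=C/Cc1cc(OCOC)c(OCOC)c([Li])c1OCOC | intermediate (not isolated)
9 | lithium (dimethylamino){2,3,6-tris(methoxymethoxy)-5-[(2E,6E)-3,7,11-trimethyldodeca-2,6,10-trien-1-yl]phenyl}methanolate (racemic, transient) | CC(C)=CCC/C(C)=C/CC/C(C)=C/Cc1cc(OCOC)c(OCOC)c(C(O[Li])N(C)C)c1OCOC | intermediate (not isolated)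
10 | 2,3,6-tris(methoxymethoxy)-5-[(2E,6E)-3,7,11-trimethyldodeca-2,6,10-trien-1-yl]benzaldehyde | CC(C)=CCC/C(C)=C/CC/C(C)=C/Cc1cc(OCOC)c(OCOC)c(C=O)c1OCOC | intermediate
11 | 5-[(2E,6E,10E)-12-hydroxy-3,7,11-trimethyldodeca-2,6,10-trien-1-yl]-2,3,6-tris(methoxymethoxy)benzaldehyde | OC/C(C)=C/CC/C(C)=C/CC/C(C)=C/Cc1cc(OCOC)c(OCOC)c(C=O)c1OCOC | intermediate (not isolated)
12 | (2E,6E,10E)-12-[3-formyl-2,4,5-tris(methoxymethoxy)phenyl]-2,6,10-trimethyldodeca-2,6,10-trienal | O=C/C(C)=C/CC/C(C)=C/CC/C(C)=C/Cc1cc(OCOC)c(OCOC)c(C=O)c1OCOC | intermediate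
13 | (2S,6E,10E)-12-[3-formyl-2,4,5-tris(methoxymethoxy)phenyl]-2,6,10-trimethyldodeca-6,10-dienoic acid | C/C(=C\Cc1cc(OCOC)c(OCOC)c(C=O)c1OCOC)CC/C=C(\C)CCC[C@H](C)C(=O)O | intermediate
14 | (2S,6E,10E)-12-(3-formyl-2,4,5-trihydroxyphenyl)-2,6,10-trimethyldodeca-6,10-dienoic acid | C/C(=C\Cc1cc(O)c(O)c(C=O)c1O)CC/C=C(\C)CCC[C@H](C)C(=O)O | target

## Step count and risks

Total steps: 7. Longest linear sequence: 7 (1 → 14).

The three steps most likely to fail:

**Step 6 (the proposed new reaction).** The enantioselectivity may be low because methyl and CH2R differ little on the azolium enol. The acyl azolium may also racemise before hydrolysis, or the carbene may be held up by the aryl aldehyde. The fallback uses known hydroxyl-directed asymmetric hydrogenation in place of carbene catalysis. It sets out from 11, isolated by chromatography when step 5 is stopped before the MnO2 stage, and comes back at 13. Ru(OAc)2[(S)-BINAP] (1 mol %) under H2 (50 atm) in MeOH at rt reduces only the allylic-alcohol olefin; the two remote trisubstituted olefins and the hindered aryl aldehyde are not substrates. This gives 5-[(2E,6E,11S)-12-hydroxy-3,7,11-trimethyldodeca-2,6-dien-1-yl]-2,3,6-tris(methoxymethoxy)benzaldehyde F10. The facial model from geraniol points to 11S with (S)-BINAP; this is confirmed on (E)-2-methylpent-2-en-1-ol, and (R)-BINAP is used otherwise. TEMPO (cat.) with PhI(OAc)2 in MeCN/H2O then oxidises the primary alcohol through its aldehyde hydrate to acid 13, leaving the non-hydrating aryl aldehyde.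

**Step 5 (late-stage allylic oxidation).** Three trisubstituted olefins compete, and the peroxide/selenium system can also attack the electron-rich aryl aldehyde in a Dakin-type oxidation. The fallback degrades and rebuilds the terminal olefin with no peroxide. It sets out from 10 and comes back at 12. NBS (1.05 equiv) in THF/H2O at 0 °C gives, with the usual terminal selectivity for farnesyl chains, the bromohydrin 5-[(2E,6E)-10-bromo-11-hydroxy-3,7,11-trimethyldodeca-2,6-dien-1-yl]-2,3,6-tris(methoxymethoxy)benzaldehyde F7. K2CO3 in MeOH closes it to the epoxide 5-[(2E,6E)-9-(3,3-dimethyloxiran-2-yl)-3,7-dimethylnona-2,6-dien-1-yl]-2,3,6-tris(methoxymethoxy)benzaldehyde F8. H5IO6 in THF/Et2O at 0 °C cleaves the epoxide to (4E,8E)-10-[3-formyl-2,4,5-tris(methoxymethoxy)phenyl]-4,8-dimethyldeca-4,8-dienal F9. A Wittig reaction of the aliphatic aldehyde with 2-(triphenylphosphoranylidene)propanal (1.05 equiv, toluene, 80 °C; the di-ortho-substituted aryl aldehyde reacts far more slowly) gives the E-enal 12.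

**Step 4 (ortho-lithiation of the farnesyl arene).** Deprotonation may be diverted to the benzylic/allylic CH2 or to the other ring hydrogen. The fallback installs the aldehyde before the side chain and fixes the regiochemistry with a silyl placeholder. It sets out from 3 and comes back at 10. Aryllithium 5, made from 3 as in step 3, is quenched with Me3SiCl to give trimethyl[2,4,5-tris(methoxymethoxy)phenyl]silane F1. n-BuLi/TMEDA lithiates F1 between the two OMOM groups to give [2,3,6-tris(methoxymethoxy)-5-(trimethylsilyl)phenyl]lithium F2. DMF converts this to lithium (dimethylamino)[2,3,6-tris(methoxymethoxy)-5-(trimethylsilyl)phenyl]methanolate F3, which gives 2,3,6-tris(methoxymethoxy)-5-(trimethylsilyl)benzaldehyde F4 on aqueous quench. Ipso-bromodesilylation with NBS in MeCN puts bromine exactly where silicon was and gives 5-bromo-2,3,6-tris(methoxymethoxy)benzaldehyde F5. Stille coupling (Pd(PPh3)4, CuI, CsF, DMF, 60 °C) with tributyl[(2E,6E)-3,7,11-trimethyldodeca-2,6,10-trien-1-yl]stannane F6, made from 4 and Bu3SnLi, then gives 10.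

## Further compounds

F1 | step 4 | trimethyl[2,4,5-tris(methoxymethoxy)phenyl]silane | C[Si](C)(C)c1cc(OCOC)c(OCOC)cc1OCOC
F2 | step 4 | [2,3,6-tris(methoxymethoxy)-5-(trimethylsilyl)phenyl]lithium | C[Si](C)(C)c1cc(OCOC)c(OCOC)c([Li])c1OCOC
F3 | step 4 | lithium (dimethylamino)[2,3,6-tris(methoxymethoxy)-5-(trimethylsilyl)phenyl]methanolate (racemic) | C[Si](C)(C)c1cc(OCOC)c(OCOC)c(C(O[Li])N(C)C)c1OCOC
F4 | step 4 | 2,3,6-tris(methoxymethoxy)-5-(trimethylsilyl)benzaldehyde | C[Si](C)(C)c1cc(OCOC)c(OCOC)c(C=O)c1OCOC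
F5 | step 4 | 5-bromo-2,3,6-tris(methoxymethoxy)benzaldehyde | Brc1cc(OCOC)c(OCOC)c(C=O)c1OCOC
F6 | step 4 | tributyl[(2E,6E)-3,7,11-trimethyldodeca-2,6,10-trien-1-yl]stannane | CCCC[Sn](CCCC)(CCCC)C/C=C(\C)CC/C=C(\C)CCC=C(C)C
F7 | step 5 | 5-[(2E,6E)-10-bromo-11-hydroxy-3,7,11-trimethyldodeca-2,6-dien-1-yl]-2,3,6-tris(methoxymethoxy)benzaldehyde (racemic) | CC(C)(O)C(Br)CC/C(C)=C/CC/C(C)=C/Cc1cc(OCOC)c(OCOC)c(C=O)c1OCOC
F8 | step 5 | 5-[(2E,6E)-9-(3,3-dimethyloxiran-2-yl)-3,7-dimethylnona-2,6-dien-1-yl]-2,3,6-tris(methoxymethoxy)benzaldehyde (racemic) | CC1(C)OC1CC/C(C)=C/CC/C(C)=C/Cc1cc(OCOC)c(OCOC)c(C=O)c1OCOC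
F9 | step 5 | (4E,8E)-10-[3-formyl-2,4,5-tris(methoxymethoxy)phenyl]-4,8-dimethyldeca-4,8-dienal | O=CCC/C(C)=C/CC/C(C)=C/Cc1cc(OCOC)c(OCOC)c(C=O)c1OCOC
F10 | step 6 | 5-[(2E,6E,11S)-12-hydroxy-3,7,11-trimethyldodeca-2,6-dien-1-yl]-2,3,6-tris(methoxymethoxy)benzaldehyde | C/C(=C\Cc1cc(OCOC)c(OCOC)c(C=O)c1OCOC)CC/C=C(\C)CCC[C@H](C)CO
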